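**Plan**

1. Retrosynthesis: the O1–C2 and C3–C4 bonds of the pyran ring of the central catechin unit (its ring C) are cut first, then the two C4–aryl interflavan bonds. This leads back to 4-O-benzylphloroglucinaldehyde, two fisetinidol C4 electrophiles made from (2R,3R)-fustin, and a cinnamaldehyde.
2. Forward: fustin is turned into a benzylated 4-methoxyflavan-3-ol. Two of these are tied through O–Si–O tethers to the two ortho hydroxyls of the aldehyde and closed onto the ring in a tethered double Friedel–Crafts reaction. Desilylation gives a bis(flavan-4-yl)salicylaldehyde, on which an aminocatalytic oxa-Michael/aldol annulation with the cinnamaldehyde closes the last ring. Decarbonylation, hydroboration and hydrogenolysis finish the route.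
3. Enabling feature: both upper units are the same (2R,3S,4R)-flavan-4-yl group. The benzene ring that becomes ring A of the central unit therefore has a twofold axis through its formyl-bearing carbon (later C4a) and its benzyloxy-bearing carbon (later C7). The two hydroxyls beside the formyl group (later O1 and 5-OH) are homotopic, so annulation through either gives the same 4→6/4→8 pattern. The formyl carbon itself becomes C4.
4. Stereochemistry: C2 and C3 of both upper units come from fustin. Both upper C4 centres come from delivery of the arene cis to O3 through the tether. C2 of the central unit comes from the (S)-diphenylprolinol silyl ether catalyst, and its C3 from hydroboration anti to the 2-aryl group.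

Key step: step 8

Remark: natural (2R,3R)-fustin is taken as a purchasable starting material; the target is read as a central (2R,3S)-catechin unit carrying two 2,3-trans-3,4-cis (2R,3S,4R) fisetinidol units at C6 and C8.

**Step 1**
Reactants: 1 (2R,3R)-fustin
Product: 2 (2R,3R)-7,3',4'-tri-O-benzylfustin
Conditions: BnBr (3.3 equiv), K2CO3, DMF, 0 °C to rt
Reagents that add atoms: benzyl bromide, BrCc1ccccc1
Why: Williamson etherification, in which the three phenolic hydroxyls are far more acidic than the C3 alcohol and should be benzylated selectively under mild carbonate conditions that leave the two stereocentres of the dihydroflavonol untouched.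

**Step 2**
Reactants: 2 (2R,3R)-7,3',4'-tri-O-benzylfustin
Product: 4 (2R,3S,4R)-7-(benzyloxy)-2-[3,4-bis(benzyloxy)phenyl]-4-methoxychroman-3-ol, via flavan-3,4-diol 3 (not isolated)
Conditions: NaBH4, THF/MeOH, 0 °C; then PPTS (cat.), MeOH, rt
Reagents that add atoms: methanol, CO
Why: Hydride reduction of the C4 ketone should give the 2,3-trans-3,4-trans diol, and acid-catalysed SN1 exchange of the benzylic 4-hydroxyl (activated by the para 7-benzyloxy group) with methanol then tells O4 from O3; the C4 configuration (drawn 4R) is of no consequence because C4 becomes planar in step 5.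

**Step 3**
Reactants: 5 2,4,6-trihydroxybenzaldehyde
Product: 6 4-(benzyloxy)-2,6-dihydroxybenzaldehyde
Conditions: BnBr (1.0 equiv), K2CO3 (1.0 equiv), DMF, 0 °C to rt
Reagents that add atoms: benzyl bromide, BrCc1ccccc1
Why: Williamson etherification of the para hydroxyl, which is the most acidic one and the only one not held in a hydrogen bond to the formyl group.

**Step 4**
Reactants: 4 (2R,3S,4R)-4-methoxyflavan-3-ol (two equivalents); 6 4-(benzyloxy)-2,6-dihydroxybenzaldehyde
Product: 8 bis-silaketal in which O2 and O6 of 6 each carry one unit of 4 through an O–Si(iPr)2–O bridge to its O3, via chlorosilyl ether 7 (not isolated)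
Conditions: 4, iPr2SiCl2 (excess), imidazole, CH2Cl2, 0 °C; excess silane removed in vacuo; then 6 (0.5 equiv), imidazole, DMAP (cat.), DMF, rt
Reagents that add atoms: dichlorodiisopropylsilane, CC(C)[Si](Cl)(Cl)C(C)C
Why: Stepwise formation of an unsymmetrical dialkoxysilane (temporary silicon tether), in which the hindered secondary alcohol should react only once with the excess dichlorosilane and the remaining Si–Cl bond is then taken by each of the two equivalent phenols of 6.

**Step 5**
Reactants: 8 bis-silaketal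
Product: 9 doubly tethered bis-adduct in which C4 of each flavan unit is bonded (4R, cis to O3) to C3 and C5 of the benzaldehyde ring
Conditions: TMSOTf (cat.), 4 Å MS, CH2Cl2 (high dilution), −78 to −30 °C; then Et3N
Reagents that add atoms: none
Why: Proposed new method: TMSOTf ionises each C4 methoxy group to the 7-benzyloxy-stabilised flavan-4-yl cation, and because the arene hangs on the 3-oxygen through a three-atom O–Si–O tether its single free ortho carbon (the other one carries the formyl group) can reach only the lobe of the cationic C4 on the side of O3 through a seven-membered transition state, which should give the 4R (3,4-cis) aryl–C4 bond at both units, whereas the untethered reaction is expected to favour the 3,4-trans isomer; the closest known reaction types are the tether-directed intramolecular arylation of flavan-4-yl cations through a diester bridge between the 3-oxygens of two flavan units and silicon-tethered intramolecular aglycon delivery.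

**Step 6**
Reactants: 9 doubly tethered bis-adduct
Product: 10 4-(benzyloxy)-3,5-bis[(2R,3S,4R)-7-(benzyloxy)-2-(3,4-bis(benzyloxy)phenyl)-3-hydroxychroman-4-yl]-2,6-dihydroxybenzaldehyde
Conditions: HF·pyridine, pyridine/THF, 0 °C to rt
Reagents that add atoms: none
Why: Fluoride-mediated desilylation should cleave both the aryl–O–Si and the alkyl–O–Si bonds of the two tethers while benzyl ethers, the aldehyde and all stereocentres stay untouched.

**Step 7**
Reactants: 11 3,4-bis(benzyloxy)benzaldehyde; 12 (triphenylphosphoranylidene)acetaldehyde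
Product: 13 (E)-3-[3,4-bis(benzyloxy)phenyl]prop-2-enal
Conditions: toluene, 80 °C
Reagents that add atoms: none
Why: Wittig olefination with a stabilised ylide, which should give the (E)-enal.

**Step 8**
Reactants: 10 bis(flavan-4-yl)-2,6-dihydroxybenzaldehyde; 13 (E)-3-[3,4-bis(benzyloxy)phenyl]prop-2-enal
Product: 15 (2R)-7-(benzyloxy)-2-[3,4-bis(benzyloxy)phenyl]-6,8-bis(flavan-4-yl)-5-hydroxy-2H-chromene-3-carbaldehyde, via oxa-Michael aldehyde 14 (not isolated)
Conditions: (S)-α,α-diphenylprolinol trimethylsilyl ether (20 mol %), 2-nitrobenzoic acid (20 mol %), 13 (1.5 equiv), 4 Å MS, toluene, rt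
Reagents that add atoms: none
Why: The secondary amine condenses with enal 13 to an (E)-iminium ion, one face of which is covered by the diphenyl(silyloxy)methyl group, so a phenolic oxygen of 10 should add to the β-carbon from the open face (oxa-Michael) and set the later C2 as R by catalyst control; should the opposite sense be found, the (R)-catalyst is used, and the minor C2 epimer is in any case a separable diastereomer. The enamine so formed attacks the neighbouring formyl carbon (the later C4) in a 6-exo-trig (enolexo) aldol closure of ring C, and loss of water and hydrolysis of the iminium ion release the 2H-chromene-3-carbaldehyde and the catalyst. The closest known reaction type is the diarylprolinol silyl ether catalysed domino oxa-Michael/aldol condensation of salicylaldehydes with cinnamaldehydes. Site selectivity is no issue, because the two hydroxyls beside the formyl group are exchanged by the twofold axis of 10 and either one leads to the same 4→6/4→8 pattern. Chemoselectivity for oxygen attack rests on the absence of any free position on the central ring, on the low nucleophilicity of the benzylated resorcinol rings, and on the fact that addition of the secondary hydroxyls is reversible and leads nowhere. The formyl group left on C3 is only the handle for enamine activation and is taken out in step 9.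

**Step 9**
Reactants: 15 (2R)-2H-chromene-3-carbaldehyde
Product: 16 (2S)-7-(benzyloxy)-2-[3,4-bis(benzyloxy)phenyl]-6,8-bis(flavan-4-yl)-2H-chromen-5-ol (flav-3-ene; same spatial arrangement at C2 as in 15)
Conditions: RhCl(PPh3)3 (1.1 equiv), toluene, 100 °C
Reagents that add atoms: none
Why: Tsuji–Wilkinson decarbonylation (oxidative addition of the formyl C–H bond, extrusion of CO, reductive elimination) should replace CHO by H with the double bond held at C3–C4, so that C2 is not touched.

**Step 10**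
Reactants: 16 flav-3-ene
Product: 18 nona-O-benzyl trimer with a (2R,3S)-flavan-3-ol central unit, via C3 alkylborane 17 (not isolated)
Conditions: BH3·THF (excess), THF, 0 °C to rt; then NaOH, H2O2, 0 °C
Reagents that add atoms: hydrogen peroxide, OO
Why: Hydroboration–oxidation of the styrene-type C3–C4 double bond, in which boron should add to C3 (away from the electron-rich ring A) on the face opposite to the C2 aryl group and is then replaced by OH with retention, setting C3 as S (2,3-trans).

**Step 11**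
Reactants: 18 nona-O-benzyl trimer
Product: 19 target, (2R,3S)-2-(3,4-dihydroxyphenyl)-6,8-bis[(2R,3S,4R)-2-(3,4-dihydroxyphenyl)-3,7-dihydroxychroman-4-yl]chroman-3,5,7-triol
Conditions: H2 (1 atm), Pd(OH)2/C, THF/MeOH, rt
Reagents that add atoms: none
Why: Hydrogenolysis of all nine benzyl ethers, under which the flavan C2–O bonds and the interflavan bonds are expected to persist.

**Compound list**

1 | (2R,3R)-fustin, (2R,3R)-2-(3,4-dihydroxyphenyl)-3,7-dihydroxychroman-4-one | Oc1ccc2c(c1)O[C@H](c1ccc(O)c(O)c1)[C@@H](O)C2=O | starting material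

2 | (2R,3R)-7-(benzyloxy)-2-[3,4-bis(benzyloxy)phenyl]-3-hydroxychroman-4-one | c1ccccc1COc1ccc2c(c1)O[C@H](c1ccc(OCc3ccccc3)c(OCc3ccccc3)c1)[C@@H](O)C2=O | intermediate

3 | (2R,3S,4R)-7-(benzyloxy)-2-[3,4-bis(benzyloxy)phenyl]chroman-3,4-diol (not isolated) | c1ccccc1COc1ccc2c(c1)O[C@H](c1ccc(OCc3ccccc3)c(OCc3ccccc3)c1)[C@@H](O)[C@@H]2O | intermediate

4 | (2R,3S,4R)-7-(benzyloxy)-2-[3,4-bis(benzyloxy)phenyl]-4-methoxychroman-3-ol | c1ccccc1COc1ccc2c(c1)O[C@H](c1ccc(OCc3ccccc3)c(OCc3ccccc3)c1)[C@@H](O)[C@@H]2OC | intermediate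

5 | 2,4,6-trihydroxybenzaldehyde | O=Cc1c(O)cc(O)cc1O | starting material

6 | 4-(benzyloxy)-2,6-dihydroxybenzaldehyde | O=Cc1c(O)cc(OCc2ccccc2)cc1O | intermediate

7 | chloro(diisopropyl)silyl ether of 4 at O3 (not isolated) | c1ccccc1COc1ccc2c(c1)O[C@H](c1ccc(OCc3ccccc3)c(OCc3ccccc3)c1)[C@@H](O[Si](Cl)(C(C)C)C(C)C)[C@@H]2OC | intermediate

8 | 4-(benzyloxy)-2,6-bis({diisopropyl[(2R,3S,4R)-7-(benzyloxy)-2-(3,4-bis(benzyloxy)phenyl)-4-methoxychroman-3-yloxy]silyl}oxy)benzaldehyde | O=Cc1c(O[Si](C(C)C)(C(C)C)O[C@@H]2[C@@H](c3ccc(OCc4ccccc4)c(OCc4ccccc4)c3)Oc3cc(OCc4ccccc4)ccc3[C@H]2OC)cc(OCc2ccccc2)cc1O[Si](C(C)C)(C(C)C)O[C@@H]1[C@@H](c2ccc(OCc3ccccc3)c(OCc3ccccc3)c2)Oc2cc(OCc3ccccc3)ccc2[C@H]1OC | intermediate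

9 | doubly tethered bis-adduct: as 8 without the methoxy groups, C4 of each chroman (4R, cis to O3) bonded to C3 and C5 of the benzaldehyde ring, each O–Si(iPr)2–O bridge closing a seven-membered 1,3-dioxa-2-silepine ring | O=Cc1c2O[Si](C(C)C)(C(C)C)O[C@@H]3[C@@H](c4ccc(OCc5ccccc5)c(OCc5ccccc5)c4)Oc4cc(OCc5ccccc5)ccc4[C@@H]3c2c(OCc2ccccc2)c2c1O[Si](C(C)C)(C(C)C)O[C@@H]1[C@@H](c3ccc(OCc4ccccc4)c(OCc4ccccc4)c3)Oc3cc(OCc4ccccc4)ccc3[C@@H]12 | intermediate

10 | 4-(benzyloxy)-3,5-bis[(2R,3S,4R)-7-(benzyloxy)-2-(3,4-bis(benzyloxy)phenyl)-3-hydroxychroman-4-yl]-2,6-dihydroxybenzaldehyde | O=Cc1c(O)c([C@H]2c3ccc(OCc4ccccc4)cc3O[C@H](c3ccc(OCc4ccccc4)c(OCc4ccccc4)c3)[C@H]2O)c(OCc2ccccc2)c([C@H]2c3ccc(OCc4ccccc4)cc3O[C@H](c3ccc(OCc4ccccc4)c(OCc4ccccc4)c3)[C@H]2O)c1O | intermediate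

11 | 3,4-bis(benzyloxy)benzaldehyde | O=Cc1ccc(OCc2ccccc2)c(OCc2ccccc2)c1 | starting material

12 | (triphenylphosphoranylidene)acetaldehyde | O=CC=P(c1ccccc1)(c1ccccc1)c1ccccc1 | starting material

13 | (E)-3-[3,4-bis(benzyloxy)phenyl]prop-2-enal | O=C/C=C/c1ccc(OCc2ccccc2)c(OCc2ccccc2)c1 | intermediate

14 | oxa-Michael aldehyde: 10 with one of its two ortho oxygens bonded to C3 of a 3-[3,4-bis(benzyloxy)phenyl]propanal unit (S at this carbon, the later C2); enamine-bound in the flask, drawn as the free aldehyde (not isolated) | O=Cc1c(O[C@H](c2ccc(OCc3ccccc3)c(OCc3ccccc3)c2)CC=O)c([C@H]2c3ccc(OCc4ccccc4)cc3O[C@H](c3ccc(OCc4ccccc4)c(OCc4ccccc4)c3)[C@H]2O)c(OCc2ccccc2)c([C@H]2c3ccc(OCc4ccccc4)cc3O[C@H](c3ccc(OCc4ccccc4)c(OCc4ccccc4)c3)[C@H]2O)c1O | intermediate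

15 | (2R)-7-(benzyloxy)-2-[3,4-bis(benzyloxy)phenyl]-6,8-bis[(2R,3S,4R)-7-(benzyloxy)-2-(3,4-bis(benzyloxy)phenyl)-3-hydroxychroman-4-yl]-5-hydroxy-2H-chromene-3-carbaldehyde | Oc1c([C@H]2c3ccc(OCc4ccccc4)cc3O[C@H](c3ccc(OCc4ccccc4)c(OCc4ccccc4)c3)[C@H]2O)c(OCc2ccccc2)c([C@H]2c3ccc(OCc4ccccc4)cc3O[C@H](c3ccc(OCc4ccccc4)c(OCc4ccccc4)c3)[C@H]2O)c2c1C=C(C=O)[C@@H](c1ccc(OCc3ccccc3)c(OCc3ccccc3)c1)O2 | intermediate

16 | (2S)-7-(benzyloxy)-2-[3,4-bis(benzyloxy)phenyl]-6,8-bis[(2R,3S,4R)-7-(benzyloxy)-2-(3,4-bis(benzyloxy)phenyl)-3-hydroxychroman-4-yl]-2H-chromen-5-ol (the descriptor at C2 changes with the loss of the formyl group, the arrangement in space does not) | Oc1c([C@H]2c3ccc(OCc4ccccc4)cc3O[C@H](c3ccc(OCc4ccccc4)c(OCc4ccccc4)c3)[C@H]2O)c(OCc2ccccc2)c([C@H]2c3ccc(OCc4ccccc4)cc3O[C@H](c3ccc(OCc4ccccc4)c(OCc4ccccc4)c3)[C@H]2O)c2c1C=C[C@@H](c1ccc(OCc3ccccc3)c(OCc3ccccc3)c1)O2 | intermediate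

17 | C3 alkylborane of 16, boron on C3 trans to the 2-aryl group, drawn as RBH2 (the hydroxyl groups are carried as borate esters until work-up; not isolated) | Oc1c([C@H]2c3ccc(OCc4ccccc4)cc3O[C@H](c3ccc(OCc4ccccc4)c(OCc4ccccc4)c3)[C@H]2O)c(OCc2ccccc2)c([C@H]2c3ccc(OCc4ccccc4)cc3O[C@H](c3ccc(OCc4ccccc4)c(OCc4ccccc4)c3)[C@H]2O)c2c1C[C@H](B)[C@@H](c1ccc(OCc3ccccc3)c(OCc3ccccc3)c1)O2 | intermediate

18 | (2R,3S)-7-(benzyloxy)-2-[3,4-bis(benzyloxy)phenyl]-6,8-bis[(2R,3S,4R)-7-(benzyloxy)-2-(3,4-bis(benzyloxy)phenyl)-3-hydroxychroman-4-yl]chroman-3,5-diol (nona-O-benzyl trimer) | Oc1c([C@H]2c3ccc(OCc4ccccc4)cc3O[C@H](c3ccc(OCc4ccccc4)c(OCc4ccccc4)c3)[C@H]2O)c(OCc2ccccc2)c([C@H]2c3ccc(OCc4ccccc4)cc3O[C@H](c3ccc(OCc4ccccc4)c(OCc4ccccc4)c3)[C@H]2O)c2c1C[C@H](O)[C@@H](c1ccc(OCc3ccccc3)c(OCc3ccccc3)c1)O2 | intermediate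

19 | (2R,3S)-2-(3,4-dihydroxyphenyl)-6,8-bis[(2R,3S,4R)-2-(3,4-dihydroxyphenyl)-3,7-dihydroxychroman-4-yl]chroman-3,5,7-triol | Oc1ccc2c(c1)O[C@H](c1ccc(O)c(O)c1)[C@@H](O)[C@H]2c1c(O)c2c(c([C@H]3c4ccc(O)cc4O[C@H](c4ccc(O)c(O)c4)[C@H]3O)c1O)O[C@H](c1ccc(O)c(O)c1)[C@@H](O)C2 | target

**Step count and risks**

Total step count: 11. Longest linear sequence: 9 steps (1, 2, 4, 5, 6, 8, 9, 10, 11).

Step 5 (proposed new method). The silylated, formyl-bearing arene may attack too slowly, so that the flavan-4-yl cation is lost by elimination or by intermolecular attack, or the tether may be cleaved by the Lewis acid before the C–C bond forms. The fallback gives up the tether and uses known chemistry. It sets out from 4 (two equivalents) and 6: an intermolecular acid-mediated Friedel–Crafts condensation (BF3·OEt2, CH2Cl2/THF, −20 to 0 °C) at the two free nuclear positions of 6 should pass through the mono-adduct F1 and give 10 together with its C4 epimers, the (4S),(4R) bis-adduct F2 and the (4S),(4S) bis-adduct F3. Compound 10 is then separated by chromatography; the untethered reaction is expected to favour the 3,4-trans linkage, so the wanted isomer would be a minor component. The route is rejoined at 10, and steps 4 to 6 fall away.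

Step 8. The oxa-Michael addition of a hydrogen-bonded phenol that is flanked by a bulky flavanyl group may be too slow, so that turnover of the amine catalyst and control of the new centre are lost. The fallback is a Petasis-type borono-Mannich condensation and sets out from 10. Aldehyde 11 is first converted with bis(pinacolatoboryl)methane and LiTMP (boron-Wittig olefination) into the (E)-alkenylboronic ester F4. Heating 10 with F4 and dibenzylamine in dioxane at 90 °C should then lead, by alkenyl transfer to the iminium ion, loss of the amine and oxa-6π-electrocyclisation of the ortho-quinone methide, to the flav-3-ene 16 and its C2 epimer F5 without control at C2. The two are diastereomers because of the six stereocentres of the flavanyl groups and are separated by chromatography. The route is rejoined at 16, and steps 7 to 9 fall away.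

Step 9. The C3–C4 double bond may migrate towards the ring oxygen through a rhodium hydride, or the 2H-chromene may open thermally with loss of the C2 configuration. The fallback exchanges carbon for oxygen at C3 with retention and sets out from 15. Conjugate reduction with [(Ph3P)CuH]6 (or a Hantzsch ester with dibenzylammonium trifluoroacetate) and equilibration with DBU should favour the diequatorial 2,3-trans aldehyde F6. Baeyer–Villiger oxidation (mCPBA, NaHCO3, CH2Cl2, 0 °C) should then give the formate F7 with retention at C3, and methanolysis (K2CO3, MeOH) gives 18. The route is rejoined at 18, and steps 9 and 10 fall away.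

**Further compounds**

F1 | step 5 | mono-adduct, 4-(benzyloxy)-3-[(2R,3S,4R)-7-(benzyloxy)-2-(3,4-bis(benzyloxy)phenyl)-3-hydroxychroman-4-yl]-2,6-dihydroxybenzaldehyde | O=Cc1c(O)c([C@H]2c3ccc(OCc4ccccc4)cc3O[C@H](c3ccc(OCc4ccccc4)c(OCc4ccccc4)c3)[C@H]2O)c(OCc2ccccc2)cc1O

F2 | step 5 | (4S),(4R) bis-adduct, epimer of 10 at C4 of one flavan unit | O=Cc1c(O)c([C@@H]2c3ccc(OCc4ccccc4)cc3O[C@H](c3ccc(OCc4ccccc4)c(OCc4ccccc4)c3)[C@H]2O)c(OCc2ccccc2)c([C@H]2c3ccc(OCc4ccccc4)cc3O[C@H](c3ccc(OCc4ccccc4)c(OCc4ccccc4)c3)[C@H]2O)c1O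

F3 | step 5 | (4S),(4S) bis-adduct, epimer of 10 at C4 of both flavan units | O=Cc1c(O)c([C@@H]2c3ccc(OCc4ccccc4)cc3O[C@H](c3ccc(OCc4ccccc4)c(OCc4ccccc4)c3)[C@H]2O)c(OCc2ccccc2)c([C@@H]2c3ccc(OCc4ccccc4)cc3O[C@H](c3ccc(OCc4ccccc4)c(OCc4ccccc4)c3)[C@H]2O)c1O

F4 | step 8 | (E)-2-{2-[3,4-bis(benzyloxy)phenyl]ethenyl}-4,4,5,5-tetramethyl-1,3,2-dioxaborolane | CC1(C)OB(/C=C/c2ccc(OCc3ccccc3)c(OCc3ccccc3)c2)OC1(C)C

F5 | step 8 | (2R)-flav-3-ene, C2 epimer of 16 | Oc1c([C@H]2c3ccc(OCc4ccccc4)cc3O[C@H](c3ccc(OCc4ccccc4)c(OCc4ccccc4)c3)[C@H]2O)c(OCc2ccccc2)c([C@H]2c3ccc(OCc4ccccc4)cc3O[C@H](c3ccc(OCc4ccccc4)c(OCc4ccccc4)c3)[C@H]2O)c2c1C=C[C@H](c1ccc(OCc3ccccc3)c(OCc3ccccc3)c1)O2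

F6 | step 9 | (2S,3S)-3-formylflavan, the 2,3-trans dihydro derivative of 15 | Oc1c([C@H]2c3ccc(OCc4ccccc4)cc3O[C@H](c3ccc(OCc4ccccc4)c(OCc4ccccc4)c3)[C@H]2O)c(OCc2ccccc2)c([C@H]2c3ccc(OCc4ccccc4)cc3O[C@H](c3ccc(OCc4ccccc4)c(OCc4ccccc4)c3)[C@H]2O)c2c1C[C@H](C=O)[C@@H](c1ccc(OCc3ccccc3)c(OCc3ccccc3)c1)O2

F7 | step 9 | 3-O-formate of 18 | Oc1c([C@H]2c3ccc(OCc4ccccc4)cc3O[C@H](c3ccc(OCc4ccccc4)c(OCc4ccccc4)c3)[C@H]2O)c(OCc2ccccc2)c([C@H]2c3ccc(OCc4ccccc4)cc3O[C@H](c3ccc(OCc4ccccc4)c(OCc4ccccc4)c3)[C@H]2O)c2c1C[C@H](OC=O)[C@@H](c1ccc(OCc3ccccc3)c(OCc3ccccc3)c1)O2
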